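**The constants.** Start from the constants that Q's readings give you. Summer and winter charge Q and Z one to one, with X above them at 2.00 equiv and 1.30 equiv, so Q and Z are the limiting reagents and the balance reads: Q charged equals Q left plus J plus L. With equal charges, the share of Q left is one over one plus a clock. Gamma's last reading gives that clock a rate of 0.00556 min⁻¹, and alpha's gives 0.0416 min⁻¹. These are readings with their scatter. The line through them, with slope 7230 K, reaches 0.157 min⁻¹ at 20 °C and 0.00946 min⁻¹ at −10 °C.

| setting | gamma | alpha | summer | winter |
|---|---|---|---|---|
| Q | 0.055 M | 0.055 M | 0.055 M | 0.055 M |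
| Z | 1 equiv | 1 equiv | 1.00 equiv | 1.00 equiv |
| X | 1.2 equiv | 1.7 equiv | 2.00 equiv | 1.30 equiv |
| temperature | −15 °C | 5 °C |  |  |
| remark | run made earlier | run made earlier | at 20 °C until 6.0 min, from then on at −10 °C | at 20 °C throughout |
| time |  |  | 12 min | 12 min |

| run | time / min | L / % | Q / % |
|---|---|---|---|
| gamma | 8.00 | 0 | 97 |
| gamma | 25.0 | 3 | 86 |
| gamma | 50.0 | 2 | 80 |
| gamma | 60.0 | 3 | 75 |
| alpha | 2.00 | 0 | 93 |
| alpha | 4.00 | 2 | 83 |
| alpha | 10.0 | 5 | 69 |
| alpha | 25.0 | 21 | 49 |

(each reading ± 2 percentage points)

- what is said of L includes G
- G is a solid; its amount is given per volume of the solution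
- the analysis behind the earlier runs scatters by 2 percentage points, standard deviation
- on the list of suspects stand: Q + Z -> J; X + J <-> L; G <-> L

* which one finishes higher in amount of L, in percent of the Q charged ("neither" within 2 percentage points) (summer / winter / neither)
* amount of L at the end, in percent of the Q charged, summer
* amount of L at the end, in percent of the Q charged, winter

**Two extremes.** Summer's clock, the rate of Q + Z at Q's charged concentration summed over the time, is 1.00; winter's is 1.89. If J became L at once, L would equal the Q gone, which is clock over one plus clock: a ceiling of 50.0% for summer and 65.4% for winter. If X left J untouched, L would stay at zero.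

**Between them.** Alpha's last reading has nearly summer's clock, 1.04, and shows L at 21% with 51.0% of Q gone, a share of 0.412. My own reckoning applies that share to both ceilings: 20.6% for summer and 26.9% for winter. Winter leads because its ceiling is higher, though its smaller X charge may lower its share.

**The forecast.** It says winter, with 19% for summer and 27% for winter, and its ceilings lie slightly above mine: “Total J + L formed is therefore about 67% in winter and 51% in summer”.

**The flasks.** winter finishes higher, with summer at 18.6% and winter at 23.6%.

    Q + Z → J (k = 0.0557 L mol⁻¹ s⁻¹, Ea = 63.0 kJ mol⁻¹)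
    X + J ⇌ L (K = 6.36 L mol⁻¹, k = 0.0212 L mol⁻¹ s⁻¹, Ea = 46.0 kJ mol⁻¹, ΔH = −63.0 kJ mol⁻¹)
    G ⇌ L, rate k3*(cs3 - [L]) while solid is left; crystals form when [L] > cs3 (solubility = 1.60 mM, k = 0.00922 s⁻¹)
    (constants at 20 °C)

**The clock again.** Summer has 53.7% of its Q gone against a ceiling of 50.0%. Its answer has moved by 5 points at 2.73 equiv of X, about winter's lead of 5.0 percentage points, so that is a run that could overturn the order. Summer's recipe with 0.14 M of Q multiplies the clock by 2.55, to 2.55, which puts the ceiling at 71.8%. That flask has 74.7% of its Q gone, and its L stands at 49.3%.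

All runs stem from a simulated flask for an exercise; the scatter is artificial.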